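**Retrosynthetic overview**
- The target comes from its O-protected form (catechol as isopropylidene ketal, ring-A phenol as isopropyl ether) by one Lewis-acid deprotection.
- The Cα–aryl bond and the methyl ester come from a light-driven, invertive 1,2-aryl shift of an (R)-α-mesyloxy aryl ketone in methanol. This turns a C–O stereocentre into the C–aryl stereocentre.
- The aryl ketone comes from an aryl Grignard reagent (2-isopropoxyphenol: iodination/bromination, then O-methylation) and the dioxolanone of dibrominated natural (R)-danshensu.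
- The only stereocentre is C2 of (R)-danshensu. The ring-B bromines are introduced on the free catechol before protection.
- No ring of the target is built, since both benzene rings are bought. Only temporary rings form: the benzodioxole ketal and the dioxolanone (together in step 2) and a transient spiro-cyclopropanone in the light step.

Assumption: the stereocentre in the given SMILES is (R) (CO2Me > aryl > CH2Ar > H), and natural sodium danshensu, (R), ≥98 % ee, is taken as a bulk-priced chiral-pool material.

**Step 1**
Reactants: 1 sodium (R)-danshensu, sodium (2R)-3-(3,4-dihydroxyphenyl)-2-hydroxypropanoate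
Product: 2 (2R)-3-(2,3-dibromo-4,5-dihydroxyphenyl)-2-hydroxypropanoic acid
Conditions: Br2 (2.05 equiv), NaOAc (1.1 equiv), AcOH, 10–15 °C, dark; NaHSO3 quench; recrystallise
Reagents that add atoms: bromine, BrBr
Why: Electrophilic aromatic bromination of a free catechol, in which the first Br enters para to one OH (product C2) and the second ortho to the other OH (product C3), because the electronically equivalent site next to the branched side chain is more hindered; the acetate buffer keeps kinetic control and the carbinol centre is untouched.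

**Step 2**
Reactants: 2 (2R)-3-(2,3-dibromo-4,5-dihydroxyphenyl)-2-hydroxypropanoic acid
Product: 3 (5R)-5-[(6,7-dibromo-2,2-dimethyl-1,3-benzodioxol-5-yl)methyl]-2,2-dimethyl-1,3-dioxolan-4-one
Conditions: Me2C(OMe)2 (8 equiv), TsOH·H2O (5 mol %), toluene, reflux, Soxhlet with 4 Å MS
Reagents that add atoms: 2,2-dimethoxypropane, COC(C)(C)OC
Why: Acid-catalysed transketalisation with one reagent protects the catechol as its isopropylidene ketal and converts the α-hydroxy acid into a 1,3-dioxolan-4-one (protection and acyl activation at once) without breaking any bond to the stereocentre.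

**Step 3**
Reactants: 4 2-(propan-2-yloxy)phenol (2-isopropoxyphenol)
Product: 6 2-bromo-4-iodo-6-(propan-2-yloxy)phenol, via 4-iodo-2-(propan-2-yloxy)phenol 5 (not isolated)
Conditions: NIS (1.0 equiv), TsOH (10 mol %), MeCN, 0 °C to rt; then NBS (1.02 equiv), 0 °C
Reagents that add atoms: N-iodosuccinimide, O=C1CCC(=O)N1I; N-bromosuccinimide, O=C1CCC(=O)N1Br
Why: Sequential electrophilic aromatic halogenation directed by the free phenol, with iodine going para and bromine then taking the only free ortho position.

**Step 4**
Reactants: 6 2-bromo-4-iodo-6-(propan-2-yloxy)phenol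
Product: 7 1-bromo-5-iodo-2-methoxy-3-(propan-2-yloxy)benzene
Conditions: MeI (1.5 equiv), K2CO3 (1.5 equiv), DMF, rt
Reagents that add atoms: iodomethane, CI
Why: Williamson ether synthesis on an acidic, halogen-flanked phenol, as in the O-methylation of 5-bromovanillin.

**Step 5**
Reactants: 7 1-bromo-5-iodo-2-methoxy-3-(propan-2-yloxy)benzene; 3 (5R)-5-[(6,7-dibromo-2,2-dimethyl-1,3-benzodioxol-5-yl)methyl]-2,2-dimethyl-1,3-dioxolan-4-one
Product: 10 (2R)-1-[3-bromo-4-methoxy-5-(propan-2-yloxy)phenyl]-3-(6,7-dibromo-2,2-dimethyl-1,3-benzodioxol-5-yl)-2-hydroxypropan-1-one, via arylmagnesium chloride 8 (not isolated), via magnesium hemiketal 9 (not isolated)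
Conditions: 7 (1.2 equiv), iPrMgCl·LiCl (1.15 equiv), THF, −30 °C, 45 min; add 3, −40 °C, 1 h; inverse quench into cold 10 % aq citric acid
Reagents that add atoms: none
Why: Iodine–magnesium exchange with turbo-Grignard is selective for C–I over C–Br, and the aryl Grignard adds only once to the five-membered lactone carbonyl because the cyclic magnesium hemiketal persists at low temperature (as in aryl additions to protected gluconolactones); the acidic quench then releases acetone and the α-hydroxy ketone with C2 untouched.

**Step 6**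
Reactants: 10 (2R)-1-[3-bromo-4-methoxy-5-(propan-2-yloxy)phenyl]-3-(6,7-dibromo-2,2-dimethyl-1,3-benzodioxol-5-yl)-2-hydroxypropan-1-one
Product: 11 (2R)-1-[3-bromo-4-methoxy-5-(propan-2-yloxy)phenyl]-3-(6,7-dibromo-2,2-dimethyl-1,3-benzodioxol-5-yl)-1-oxopropan-2-yl methanesulfonate
Conditions: MsCl (1.3 equiv), Et3N (1.6 equiv), CH2Cl2, −20 °C, 30 min
Reagents that add atoms: methanesulfonyl chloride, CS(=O)(=O)Cl
Why: O-Sulfonylation changes only the O–H bond, so the (R) configuration is retained, and the low temperature and short time avoid enolisation or elimination.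

**Step 7**
Reactants: 11 (2R)-1-[3-bromo-4-methoxy-5-(propan-2-yloxy)phenyl]-3-(6,7-dibromo-2,2-dimethyl-1,3-benzodioxol-5-yl)-1-oxopropan-2-yl methanesulfonate
Product: 12 methyl (2R)-2-[3-bromo-4-methoxy-5-(propan-2-yloxy)phenyl]-3-(6,7-dibromo-2,2-dimethyl-1,3-benzodioxol-5-yl)propanoate
Conditions: hν (350 nm UVA, FEP flow coil), MeOH–HFIP 4:1 (0.02 M), 2,6-lutidine (1.2 equiv), Ar-sparged, 0 °C
Reagents that add atoms: methanol, CO
Why: Proposed new method: excitation of the aroyl chromophore (λ > 320 nm, where the non-conjugated dibromobenzodioxole is transparent) weakens the Cα–OMs bond that is aligned with the carbonyl π system and H-bonded to HFIP, so mesylate leaves while the aryl ipso carbon bonds to Cα from the face anti to it, giving a bridged spiro-cyclopropanone (phenonium-type) species that methanol opens at the acyl carbon with re-aromatisation; the aryl group therefore arrives on Cα with inversion and the (R)-C–O centre becomes the (R)-C–aryl centre (same letter because the CIP ranking changes); the closest known reaction types are the photo-Favorskii-type 1,2-aryl migration of p-alkoxy/p-hydroxyphenacyl halides and phosphates and of α-chloropropiophenones, and the thermal invertive 1,2-aryl shift of α-sulfonyloxy ketals, whereas an enantiospecific light-driven shift with a sulfonate leaving group on a β-aryl, polybrominated ketone has not been shown.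

**Step 8**
Reactants: 12 methyl (2R)-2-[3-bromo-4-methoxy-5-(propan-2-yloxy)phenyl]-3-(6,7-dibromo-2,2-dimethyl-1,3-benzodioxol-5-yl)propanoate
Product: 13 methyl (2R)-2-(3-bromo-5-hydroxy-4-methoxyphenyl)-3-(2,3-dibromo-4,5-dihydroxyphenyl)propanoate
Conditions: BCl3 (5 equiv), CH2Cl2, −78 to −10 °C, 2 h; MeOH then water quench
Reagents that add atoms: none
Why: Lewis-acid ether cleavage with BCl3 removes the secondary isopropyl ether and ionises the isopropylidene ketal much faster than it attacks aryl methyl ethers or the methyl ester below 0 °C, and the non-basic medium does not epimerise the α-aryl ester centre.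

**Compound list**
1 | sodium (2R)-3-(3,4-dihydroxyphenyl)-2-hydroxypropanoate (sodium danshensu) | O[C@H](Cc1ccc(O)c(O)c1)C(=O)[O-].[Na+] | starting material
2 | (2R)-3-(2,3-dibromo-4,5-dihydroxyphenyl)-2-hydroxypropanoic acid | O[C@H](Cc1cc(O)c(O)c(Br)c1Br)C(=O)O | intermediate
3 | (5R)-5-[(6,7-dibromo-2,2-dimethyl-1,3-benzodioxol-5-yl)methyl]-2,2-dimethyl-1,3-dioxolan-4-one | CC1(C)O[C@H](Cc2cc3OC(C)(C)Oc3c(Br)c2Br)C(=O)O1 | intermediate
4 | 2-(propan-2-yloxy)phenol | CC(C)Oc1ccccc1O | starting material
5 | 4-iodo-2-(propan-2-yloxy)phenol | CC(C)Oc1cc(I)ccc1O | intermediate (not isolated)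
6 | 2-bromo-4-iodo-6-(propan-2-yloxy)phenol | CC(C)Oc1cc(I)cc(Br)c1O | intermediate
7 | 1-bromo-5-iodo-2-methoxy-3-(propan-2-yloxy)benzene | COc1c(Br)cc(I)cc1OC(C)C | intermediate
8 | [3-bromo-4-methoxy-5-(propan-2-yloxy)phenyl]magnesium chloride (LiCl complex) | COc1c(Br)cc([Mg]Cl)cc1OC(C)C | intermediate (not isolated)
9 | chloromagnesium (5R)-4-[3-bromo-4-methoxy-5-(propan-2-yloxy)phenyl]-5-[(6,7-dibromo-2,2-dimethyl-1,3-benzodioxol-5-yl)methyl]-2,2-dimethyl-1,3-dioxolan-4-olate (C4 undefined) | CC1(C)O[C@H](Cc2cc3OC(C)(C)Oc3c(Br)c2Br)C(O[Mg]Cl)(c2cc(Br)c(OC)c(OC(C)C)c2)O1 | intermediate (not isolated)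
10 | (2R)-1-[3-bromo-4-methoxy-5-(propan-2-yloxy)phenyl]-3-(6,7-dibromo-2,2-dimethyl-1,3-benzodioxol-5-yl)-2-hydroxypropan-1-one | O[C@H](Cc1cc2OC(C)(C)Oc2c(Br)c1Br)C(=O)c1cc(Br)c(OC)c(OC(C)C)c1 | intermediate
11 | (2R)-1-[3-bromo-4-methoxy-5-(propan-2-yloxy)phenyl]-3-(6,7-dibromo-2,2-dimethyl-1,3-benzodioxol-5-yl)-1-oxopropan-2-yl methanesulfonate | CS(=O)(=O)O[C@H](Cc1cc2OC(C)(C)Oc2c(Br)c1Br)C(=O)c1cc(Br)c(OC)c(OC(C)C)c1 | intermediate
12 | methyl (2R)-2-[3-bromo-4-methoxy-5-(propan-2-yloxy)phenyl]-3-(6,7-dibromo-2,2-dimethyl-1,3-benzodioxol-5-yl)propanoate | COC(=O)[C@H](Cc1cc2OC(C)(C)Oc2c(Br)c1Br)c1cc(Br)c(OC)c(OC(C)C)c1 | intermediate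
13 | methyl (2R)-2-(3-bromo-5-hydroxy-4-methoxyphenyl)-3-(2,3-dibromo-4,5-dihydroxyphenyl)propanoate | COC(=O)[C@H](Cc1cc(O)c(O)c(Br)c1Br)c1cc(O)c(OC)c(Br)c1 | target

**Totals**
Total step count: 8.
Longest linear sequence: 6 (steps 1, 2, 5, 6, 7, 8).

**Three steps most likely to fail**

Step 7 (the proposed new step).
- A free, planar α-keto radical or ion pair could erode the ee.
- C–O homolysis followed by H-abstraction from methanol would give the reduced dihydrochalcone.
- The triplet of the bromoaryl ketone could lose bromine.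
- The β-aryl ring can quench the excited state or take part in the ionisation itself.
- The flanked 4-OMe group also makes ring A a weaker migrating group than p-anisyl.
- The ee of 12 is checked by chiral HPLC against 11.
- The fallback uses known chemistry and sets out from 11. Trimethyl orthoformate in MeOH with catalytic MsOH at 50 °C converts the ketone into the α-mesyloxy dimethyl ketal F6. Heating this in MeOH–H2O 7:3 over CaCO3 (sealed tube, about 100 °C) triggers the established thermal, aryl-assisted 1,2-shift with clean inversion and gives 12, where the route is rejoined.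

Step 1.
- The second bromine may partly enter the position between the OH and the side chain.
- A third bromine may also add, and the isomers may be hard to separate.
- The fallback sets out from 1 and moves regiocontrol from electrophilic substitution to C–H borylation. Acidification with HCl and transketalisation as in step 2 give the unbrominated bis-acetonide F1.
- Ir-catalysed borylation ([Ir(OMe)(cod)]2, dtbpy, B2pin2, THF, 60 °C) goes to the only ring C–H that has no carbon substituent beside it and lies next to a ring oxygen, giving the 7-boronate F2.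
- NBS with catalytic CuBr in MeCN exchanges boron for bromine to give the 7-bromide F3. A second equivalent of NBS then brominates C6, para to the ring oxygen, as 3-bromo-4,5-dialkoxybenzyl compounds do. The product is 3, where the route is rejoined.

Step 5.
- The hemiketal may collapse early, leading to double addition.
- The Grignard reagent may enolise the dioxolanone, which would cost ee.
- Leftover iPrMgCl may exchange with the activated vicinal dibromide.
- The fallback sets out from 3 and installs the leaving group before the C–C bond. Me(MeO)NH·HCl/AlMe3 in CH2Cl2 at 0 °C opens the dioxolanone to the α-hydroxy Weinreb amide F4. MsCl/Et3N gives the α-mesyloxy Weinreb amide F5.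
- Grignard reagent 8 adds to F5 at −20 °C through the stable five-membered chelate, which cannot over-add. Work-up delivers 11 directly, so the route is rejoined there and step 6 is skipped.

**Further compounds**
F1 | step 1 | (5R)-5-[(2,2-dimethyl-1,3-benzodioxol-5-yl)methyl]-2,2-dimethyl-1,3-dioxolan-4-one | CC1(C)O[C@H](Cc2ccc3OC(C)(C)Oc3c2)C(=O)O1
F2 | step 1 | (5R)-5-{[2,2-dimethyl-7-(4,4,5,5-tetramethyl-1,3,2-dioxaborolan-2-yl)-1,3-benzodioxol-5-yl]methyl}-2,2-dimethyl-1,3-dioxolan-4-one | CC1(C)O[C@H](Cc2cc(B3OC(C)(C)C(C)(C)O3)c3OC(C)(C)Oc3c2)C(=O)O1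
F3 | step 1 | (5R)-5-[(7-bromo-2,2-dimethyl-1,3-benzodioxol-5-yl)methyl]-2,2-dimethyl-1,3-dioxolan-4-one | CC1(C)O[C@H](Cc2cc(Br)c3OC(C)(C)Oc3c2)C(=O)O1
F4 | step 5 | (2R)-3-(6,7-dibromo-2,2-dimethyl-1,3-benzodioxol-5-yl)-2-hydroxy-N-methoxy-N-methylpropanamide | O[C@H](Cc1cc2OC(C)(C)Oc2c(Br)c1Br)C(=O)N(C)OC
F5 | step 5 | (2R)-3-(6,7-dibromo-2,2-dimethyl-1,3-benzodioxol-5-yl)-1-[methoxy(methyl)amino]-1-oxopropan-2-yl methanesulfonate | CS(=O)(=O)O[C@H](Cc1cc2OC(C)(C)Oc2c(Br)c1Br)C(=O)N(C)OC
F6 | step 7 | (2R)-1-[3-bromo-4-methoxy-5-(propan-2-yloxy)phenyl]-3-(6,7-dibromo-2,2-dimethyl-1,3-benzodioxol-5-yl)-1,1-dimethoxypropan-2-yl methanesulfonate | CS(=O)(=O)O[C@H](Cc1cc2OC(C)(C)Oc2c(Br)c1Br)C(OC)(OC)c1cc(Br)c(OC)c(OC(C)C)c1
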